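**Retrosynthetic overview**
- The C4 methyl ether comes from a 4-hydroxy enone, which comes from the 6,6-disubstituted cyclohex-3-enone by epoxidation of C3=C4 anti to the allyl group and E1cB opening; the C8 acetate comes from the C8 alcohol.
- Key disconnection, C7–C8 together with C5–C6: C8 is an aryl carbinol carbon (an aldehyde carbon), C7 a former alkene carbon and C6 a quaternary carbon alpha to the C1 ketone. This is the array left when a Prins addition to a 1-alkenylcyclopent-3-enyl silyl ether is ended by a pinacol shift.
- Ring order: the arene and the cyclopentene are bought; the cyclohexenone is the only ring made, by five-to-six ring enlargement in the key step (an epoxide ring appears briefly afterwards).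
- The silyl ether comes from cyclopent-3-en-1-one and a Z-alkenylcerium reagent made from (Z)-3-iodohexa-2,5-diene (α-iodo ylide olefination of acetaldehyde). Trans-hydrometalation of hex-5-en-2-yne is avoided because nothing distinguishes its two alkyne carbons (methyl against allyl CH2).

Key step: step 4

Remark: the sense of induction of the chiral acid in step 4 cannot be predicted with certainty; the catalyst enantiomer is fixed in a first screen so that C7 and C8 come out (S,S).

Step 1
Reactants: 1 but-3-en-1-yltriphenylphosphonium bromide; 2 acetaldehyde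
Product: 6 (2Z)-3-iodohexa-2,5-diene, via phosphorus ylide 3 (not isolated), via iodophosphonium iodide 4 (not isolated), via iodo ylide 5 (not isolated)
Conditions: n-BuLi, THF, 0 °C; I2, −78 °C; NaN(SiMe3)2, −20 °C; then 2, −78 °C to rt
Reagents that add atoms: iodine, [I][I]
Why: A Wittig olefination with an α-iodo ylide (the trisubstituted variant of the Stork–Zhao iodo-olefination) places the aldehyde substituent cis to iodine, so methyl and iodine should end up cis, which is the geometry the later anti addition requires.

Step 2
Reactants: 6 (2Z)-3-iodohexa-2,5-diene; 7 cyclopent-3-en-1-one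
Product: 10 1-[(2Z)-hexa-2,5-dien-3-yl]cyclopent-3-en-1-ol, via alkenyllithium 8 (not isolated), via alkenylcerium dichloride 9 (not isolated)
Conditions: t-BuLi (2 equiv), Et2O, −78 °C; CeCl3, THF, −78 °C; then 7, −78 °C; aq. NH4Cl
Reagents that add atoms: none
Why: Iodine–lithium exchange keeps the alkene geometry, and the weakly basic organocerium reagent should add 1,2 to the easily enolized β,γ-unsaturated ketone without deprotonating it; the new carbinol carbon is not stereogenic because the ring is symmetric.

Step 3
Reactants: 10 1-[(2Z)-hexa-2,5-dien-3-yl]cyclopent-3-en-1-ol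
Product: 11 trimethyl({1-[(2Z)-hexa-2,5-dien-3-yl]cyclopent-3-en-1-yl}oxy)silane
Conditions: TMSCl, imidazole, DMF, 0 °C to rt
Reagents that add atoms: chlorotrimethylsilane, C[Si](C)(C)Cl
Why: Silylation of a tertiary alcohol with a chlorosilane and imidazole runs under non-acidic conditions, which should leave the ionizable tertiary allylic C–O bond and the alkene geometry untouched.

Step 4
Reactants: 11 trimethyl({1-[(2Z)-hexa-2,5-dien-3-yl]cyclopent-3-en-1-yl}oxy)silane; 12 3,4,5-trimethoxybenzaldehyde
Product: 14 (6R)-6-allyl-6-[(1S,2S)-1-hydroxy-1-(3,4,5-trimethoxyphenyl)propan-2-yl]cyclohex-3-en-1-one, via silyl ether ketone 13 (not isolated)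
Conditions: chiral imidodiphosphorimidate Brønsted acid (IDPi, two 3,3′-diaryl-BINOL units, N-triflyl groups, 3 mol %), toluene, −78 °C; then aq. citric acid, THF, 0 °C
Reagents that add atoms: none
Why: Proposed new method: the protonated or in-flask silylated IDPi holds aldehyde 12 as an oxocarbenium ion inside its chiral anion, the trisubstituted alkene of 11 attacks it through C7 (new C7–C8 bond), and the charge building at C6 is quenched in the same event by antiperiplanar 1,2-shift of a ring CH2 from the silyloxy carbon (new C5–C6 bond), after which the silyl group passes from the C1 oxocarbenium ion by way of the catalyst to O8, giving 13, which the work-up hydrolyses to 14. The closest known reactions are the Lewis-acid Prins–pinacol ring enlargement of 1-alkenylcycloalkanol silyl ethers with acetals and chiral-acid-catalysed semipinacol shifts of allylic alcohols; an aldehyde partner under a confined chiral acid has not been shown. The cyclohex-3-enone ring is closed by ring enlargement (five to six, 1,2-alkyl shift) and not by cyclization, and the symmetric cyclopentene gives the same skeleton whichever CH2 migrates. C7 and C8 are set by the catalyst, which has to pair the Si face of C7 with the Si face of the aldehyde in the open transition state expected for such additions (anti methyl/oxygen relationship), and C6 follows from C7 because electrophile and migrating carbon add anti across the Z-alkene (migration onto the Re face of C6). The step needs one of three alkenes to react and the 1,2-shift to outrun proton loss and Friedel–Crafts closure onto the aryl ring; the silyloxy-flanked trisubstituted alkene is the most nucleophilic, and the migrating bond on the adjacent carbinol carbon is already aligned with the developing cation.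

Step 5
Reactants: 14 (6R)-6-allyl-6-[(1S,2S)-1-hydroxy-1-(3,4,5-trimethoxyphenyl)propan-2-yl]cyclohex-3-en-1-one
Product: 15 (6R)-6-allyl-6-[(1S,2S)-1-acetoxy-1-(3,4,5-trimethoxyphenyl)propan-2-yl]cyclohex-3-en-1-one
Conditions: Ac2O, pyridine, DMAP (cat.), CH2Cl2, 0 °C
Reagents that add atoms: acetic anhydride, CC(=O)OC(C)=O
Why: DMAP-catalysed acylation of the secondary benzylic alcohol should trap the open form of the γ-hydroxy ketone/hemiketal pair, run cold so that the β,γ-alkene stays out of conjugation; C8 keeps its configuration because its C–O bond is not broken.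

Step 6
Reactants: 15 (6R)-6-allyl-6-[(1S,2S)-1-acetoxy-1-(3,4,5-trimethoxyphenyl)propan-2-yl]cyclohex-3-en-1-one
Product: 17 (4R,6R)-6-allyl-4-hydroxy-6-[(1S,2S)-1-acetoxy-1-(3,4,5-trimethoxyphenyl)propan-2-yl]cyclohex-2-en-1-one, via epoxy ketone 16 (not isolated)
Conditions: mCPBA (1.05 equiv), NaHCO3, CH2Cl2, 0 °C; then Et3N (3 equiv), 0 °C to rt
Reagents that add atoms: 3-chloroperbenzoic acid, O=C(OO)c1cccc(Cl)c1
Why: Prilezhaev epoxidation should choose the cis-disubstituted ring alkene over the monosubstituted allyl alkene and approach anti to the pseudoaxial allyl group at C6 (the branched C7 substituent sitting pseudoequatorial), and the amine then opens the β,γ-epoxy ketone by E1cB elimination from C2 without breaking the C4–O bond, so the epoxidation face sets C4 as R.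

Step 7
Reactants: 17 (4R,6R)-6-allyl-4-hydroxy-6-[(1S,2S)-1-acetoxy-1-(3,4,5-trimethoxyphenyl)propan-2-yl]cyclohex-2-en-1-one
Product: 18 (4R,6R)-6-allyl-4-methoxy-6-[(1S,2S)-1-acetoxy-1-(3,4,5-trimethoxyphenyl)propan-2-yl]cyclohex-2-en-1-one (the target)
Conditions: Me3OBF4, 1,8-bis(dimethylamino)naphthalene, 4 Å MS, CH2Cl2, 0 °C to rt
Reagents that add atoms: trimethyloxonium tetrafluoroborate, C[O+](C)C.F[B-](F)(F)F
Why: O-Methylation with a trialkyloxonium salt and a hindered non-nucleophilic amine runs under nearly neutral conditions that should spare the acetate and the enone, and only the O–H bond reacts, so C4 is not touched.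

**Compound list**
1 | but-3-en-1-yltriphenylphosphonium bromide | C=CCC[P+](c1ccccc1)(c1ccccc1)c1ccccc1.[Br-] | starting material
2 | acetaldehyde | CC=O | starting material
3 | but-3-en-1-ylidenetriphenylphosphorane | C=CCC=P(c1ccccc1)(c1ccccc1)c1ccccc1 | intermediate
4 | (1-iodobut-3-en-1-yl)triphenylphosphonium iodide (racemic) | C=CCC(I)[P+](c1ccccc1)(c1ccccc1)c1ccccc1.[I-] | intermediate
5 | (1-iodobut-3-en-1-ylidene)triphenylphosphorane | C=CCC(I)=P(c1ccccc1)(c1ccccc1)c1ccccc1 | intermediate
6 | (2Z)-3-iodohexa-2,5-diene (iodine cis to the methyl group) | C/C=C(\I)CC=C | intermediate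
7 | cyclopent-3-en-1-one | O=C1CC=CC1 | starting material
8 | (2E)-hexa-2,5-dien-3-yllithium (lithium cis to the methyl group, geometry of 6 retained) | C/C=C(\[Li])CC=C | intermediate
9 | dichloro[(2Z)-hexa-2,5-dien-3-yl]cerium (nominal formula RCeCl2, cerium cis to the methyl group) | C/C=C(\[Ce](Cl)Cl)CC=C | intermediate
10 | 1-[(2Z)-hexa-2,5-dien-3-yl]cyclopent-3-en-1-ol (methyl cis to the carbinol carbon) | C=CC/C(=C/C)C1(O)CC=CC1 | intermediate
11 | trimethyl({1-[(2Z)-hexa-2,5-dien-3-yl]cyclopent-3-en-1-yl}oxy)silane | C=CC/C(=C/C)C1(O[Si](C)(C)C)CC=CC1 | intermediate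
12 | 3,4,5-trimethoxybenzaldehyde | COc1cc(C=O)cc(OC)c1OC | starting material
13 | (6R)-6-allyl-6-[(1S,2S)-1-(trimethylsilyloxy)-1-(3,4,5-trimethoxyphenyl)propan-2-yl]cyclohex-3-en-1-one | C=CC[C@]1([C@H](C)[C@H](O[Si](C)(C)C)c2cc(OC)c(OC)c(OC)c2)CC=CCC1=O | intermediate
14 | (6R)-6-allyl-6-[(1S,2S)-1-hydroxy-1-(3,4,5-trimethoxyphenyl)propan-2-yl]cyclohex-3-en-1-one | C=CC[C@]1([C@H](C)[C@H](O)c2cc(OC)c(OC)c(OC)c2)CC=CCC1=O | intermediate
15 | (6R)-6-allyl-6-[(1S,2S)-1-acetoxy-1-(3,4,5-trimethoxyphenyl)propan-2-yl]cyclohex-3-en-1-one | C=CC[C@]1([C@H](C)[C@H](OC(C)=O)c2cc(OC)c(OC)c(OC)c2)CC=CCC1=O | intermediate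
16 | (3S,4R,6R)-6-allyl-3,4-epoxy-6-[(1S,2S)-1-acetoxy-1-(3,4,5-trimethoxyphenyl)propan-2-yl]cyclohexan-1-one (epoxide oxygen anti to the allyl group) | C=CC[C@]1([C@H](C)[C@H](OC(C)=O)c2cc(OC)c(OC)c(OC)c2)C[C@H]3O[C@H]3CC1=O | intermediate
17 | (4R,6R)-6-allyl-4-hydroxy-6-[(1S,2S)-1-acetoxy-1-(3,4,5-trimethoxyphenyl)propan-2-yl]cyclohex-2-en-1-one | C=CC[C@]1([C@H](C)[C@H](OC(C)=O)c2cc(OC)c(OC)c(OC)c2)C[C@@H](O)C=CC1=O | intermediate
18 | (4R,6R)-6-allyl-4-methoxy-6-[(1S,2S)-1-acetoxy-1-(3,4,5-trimethoxyphenyl)propan-2-yl]cyclohex-2-en-1-one | C=CC[C@]1([C@H](C)[C@H](OC(C)=O)c2cc(OC)c(OC)c(OC)c2)C[C@@H](OC)C=CC1=O | target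

**Step count**
Total: 7 steps. Longest linear sequence: 7 steps (1 to 18).

**Steps most likely to fail**

First, step 4 (proposed new method). The strong acid may ionize the tertiary allylic silyl ether before the aldehyde is engaged. The C6 cation may lose a proton or close onto the electron-rich aryl ring instead of triggering the shift. Face selection with the electron-rich aldehyde may be poor, and the benzylic silyl ether or the β,γ-alkene of the product may not survive the acid. The fallback uses two established reaction types: the acetal-initiated Prins–pinacol ring enlargement under a stoichiometric Lewis acid, and stereocontrol by a C2-symmetric diol acetal. It sets out from 12 (with 11) and comes back at 14. Aldehyde 12 is condensed with (2R,4R)-pentane-2,4-diol (PPTS, benzene, removal of water) to (4R,6R)-4,6-dimethyl-2-(3,4,5-trimethoxyphenyl)-1,3-dioxane F1. TiCl4 in CH2Cl2 at −78 °C should open the acetal at the oxygen next to the axial methyl group, and the alkene of 11 attacks with inversion and ring enlargement. By that model the (R,R) diol should give the 8S centre, and aqueous work-up should give (6R)-6-allyl-6-[(1S,2S)-1-{[(2R,4R)-4-hydroxypentan-2-yl]oxy}-1-(3,4,5-trimethoxyphenyl)propan-2-yl]cyclohex-3-en-1-one F2. Oxidation of the auxiliary hydroxyl with Dess–Martin periodinane would give (6R)-6-allyl-6-[(1S,2S)-1-{[(2R)-4-oxopentan-2-yl]oxy}-1-(3,4,5-trimethoxyphenyl)propan-2-yl]cyclohex-3-en-1-one F3. β-Elimination with dibenzylammonium trifluoroacetate (toluene, 50 °C) then releases 14. The C7/C8 relationship rests here on the inherent open-transition-state preference, and a minor diastereomer would have to be removed by chromatography.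

Second, step 6. The peracid may approach syn to the allyl group if the ring does not adopt the expected conformation, may also attack the allyl alkene, and the epoxy ketone may open before it is handled. The fallback sets C4 by reagent-controlled carbonyl reduction instead of substrate-controlled epoxidation; it sets out from 15 and comes back at 17. The epoxidation and opening are run without regard to the face, giving 17 together with its epimer (4S,6R)-6-allyl-4-hydroxy-6-[(1S,2S)-1-acetoxy-1-(3,4,5-trimethoxyphenyl)propan-2-yl]cyclohex-2-en-1-one F4. The mixture is oxidized (Dess–Martin periodinane, NaHCO3, CH2Cl2) to (5R)-5-allyl-5-[(1S,2S)-1-acetoxy-1-(3,4,5-trimethoxyphenyl)propan-2-yl]cyclohex-2-ene-1,4-dione F5. The C4 carbonyl, less hindered than the C1 carbonyl beside the quaternary carbon, is reduced with catecholborane and (S)-2-methyl-CBS-oxazaborolidine (toluene, −78 °C). By the usual model, with the vinyl carbon as the large group, this should give the 4R alcohol 17.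

Third, step 1. With the small aldehyde the Z-selectivity of the iodo-olefination may erode, conversion may be low, and the volatile iodide may be lost on isolation; any E-iodide would be carried through to the C7 epimer. The fallback is a stereospecific alkoxide-directed carbomagnesiation; it sets out from 7 and comes back at 10, replacing steps 1 and 2. Ethynylmagnesium bromide (THF, −78 to 0 °C) adds to 7 to give 1-ethynylcyclopent-3-en-1-ol F6. Allylmagnesium bromide with catalytic CuI (Et2O/THF, −20 °C to rt) should add anti across the alkyne under direction by the magnesium alkoxide, with allyl on the proximal carbon, to give the chelate 4-allyl-1-oxa-2-magnesaspiro[4.4]nona-3,7-diene F7. Iodine converts this with retention into 1-[(1Z)-1-iodopenta-1,4-dien-2-yl]cyclopent-3-en-1-ol F8. Negishi coupling with MeZnCl and Pd(PPh3)4 (THF, 40 °C) then places the methyl group cis to the carbinol carbon and should give 10 as a single alkene isomer.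

**Further compounds**
F1 | step 4 | (4R,6R)-4,6-dimethyl-2-(3,4,5-trimethoxyphenyl)-1,3-dioxane | C[C@@H]1C[C@@H](C)OC(c2cc(OC)c(OC)c(OC)c2)O1
F2 | step 4 | (6R)-6-allyl-6-[(1S,2S)-1-{[(2R,4R)-4-hydroxypentan-2-yl]oxy}-1-(3,4,5-trimethoxyphenyl)propan-2-yl]cyclohex-3-en-1-one | C=CC[C@]1([C@H](C)[C@H](O[C@H](C)C[C@@H](C)O)c2cc(OC)c(OC)c(OC)c2)CC=CCC1=O
F3 | step 4 | (6R)-6-allyl-6-[(1S,2S)-1-{[(2R)-4-oxopentan-2-yl]oxy}-1-(3,4,5-trimethoxyphenyl)propan-2-yl]cyclohex-3-en-1-one | C=CC[C@]1([C@H](C)[C@H](O[C@H](C)CC(C)=O)c2cc(OC)c(OC)c(OC)c2)CC=CCC1=O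
F4 | step 6 | (4S,6R)-6-allyl-4-hydroxy-6-[(1S,2S)-1-acetoxy-1-(3,4,5-trimethoxyphenyl)propan-2-yl]cyclohex-2-en-1-one | C=CC[C@]1([C@H](C)[C@H](OC(C)=O)c2cc(OC)c(OC)c(OC)c2)C[C@H](O)C=CC1=O
F5 | step 6 | (5R)-5-allyl-5-[(1S,2S)-1-acetoxy-1-(3,4,5-trimethoxyphenyl)propan-2-yl]cyclohex-2-ene-1,4-dione | C=CC[C@]1([C@H](C)[C@H](OC(C)=O)c2cc(OC)c(OC)c(OC)c2)CC(=O)C=CC1=O
F6 | step 1 | 1-ethynylcyclopent-3-en-1-ol | C#CC1(O)CC=CC1
F7 | step 1 | 4-allyl-1-oxa-2-magnesaspiro[4.4]nona-3,7-diene | C=CCC1=C[Mg]OC12CC=CC2
F8 | step 1 | 1-[(1Z)-1-iodopenta-1,4-dien-2-yl]cyclopent-3-en-1-ol | C=CC/C(=C/I)C1(O)CC=CC1
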